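A pitfall of percent curves is that two of them lying on each other invite a rate constant, which is then carried over to a smaller charge.

| flask | substrate | scavenger | gas | remark | time |
|---|---|---|---|---|---|
| Monday's | 54 mM | 43.2 mM | 9.7 mM (held) | run made earlier |  |
| Saturday's | 72 mM | 43.2 mM | 9.7 mM (held) | run made earlier |  |
| epsilon | 36 mM | 43.0 mM | 9.7 mM (held) |  | 10 h |
| eta | 36 mM | 86.0 mM | 9.7 mM (held) |  | 10 h |

| run | time / h | substrate / % | bis adduct / % |
|---|---|---|---|
| Monday's | 0.200 | 100.5 | 0 |
| Monday's | 0.500 | 98.5 | 0.6 |
| Monday's | 1.00 | 96.3 | 0 |
| Monday's | 1.50 | 93.2 | 0 |
| Monday's | 2.00 | 91.7 | 0.6 |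
| Monday's | 3.00 | 86.9 | 1.3 |
| Monday's | 4.00 | 83.1 | 2.4 |
| Saturday's | 0.200 | 98.8 | 0 |
| Saturday's | 0.500 | 98.6 | 0 |
| Saturday's | 1.00 | 95.9 | 0 |
| Saturday's | 1.50 | 95.6 | 0 |
| Saturday's | 2.00 | 93.4 | 0 |
| Saturday's | 3.00 | 89.3 | 0 |
| Saturday's | 4.00 | 82.1 | 1.8 |

(scatter of a reading: 1 percentage point)

- at the start none of the gas is in solution
- no earlier run changes the charge of scavenger; that part of a forecast is a guess

- part of the substrate that has reacted at the end, epsilon
- part of the substrate that has reacted at the end, eta
- what raising the concentration of scavenger from its lowest to its highest value here does to the part of the substrate that has reacted (changes below 5 percentage points count as none) (no change / it falls / it rises)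

One chemist reads Monday's and Saturday's runs as pseudo-first-order decay, so that percent lost depends on time and not on charge. The forecast is that chemist's: 36% for epsilon, 36% for eta, no change, on the ground that “Substrate concentration shouldn't matter.”

The other chemist counts gas. It starts undissolved, and a bis adduct has taken it up twice, so the last Saturday reading shows uptake of 19.7% of that charge, reacted substrate plus bis adduct. Monday's uptake, 19.3% of a smaller charge, is the lower amount, so this chemist takes Saturday's as the measure of what the gas can deliver. Scaled by charge and time, that gives the turnover count, the gas delivered in charges of substrate: 0.985 for epsilon. The reacted fraction should then lie between 49.2%, with every reacted substrate loaded twice, and 98.5%, with each loaded once. That is this chemist's reckoning, and the forecast's number lies below its lower end. Scavenger does not enter the count, so eta should match epsilon, which is a guess.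

The simulation gives 57.7% for epsilon and 58.1% for eta, so the answer on the trend is no change, the difference being 0.35 percentage points.

    substrate + reagent → mono adduct + released group (k = 76.0 M⁻¹ h⁻¹)
    reagent + mono adduct → bis adduct + released group (k = 72.0 M⁻¹ h⁻¹)
    reagent + released group ⇌ idle adduct, settled at all times (K = 72.0 M⁻¹)
    scavenger + released group → scavenged by-product (k = 23.0 M⁻¹ h⁻¹)
    gas ⇌ reagent, rate k5*(csat - [reagent]) (kL = 0.350 h⁻¹)

Epsilon's result lies inside the count's bracket. At 4.94 h in epsilon, the first step gives reagent a half-life of 0.37 h, shorter than the 1.98 h of the gas crossing. Reagent stands at 1.16 mM at 5.00 h, against a saturation of 9.7 mM. The first-order view keeps the range it was read from: at the last readings, Monday's and Saturday's substrate differ by 1 point, with a scatter of 1 point.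

Take epsilon's flask with 90 mM of substrate: the count falls to 0.394, so the reacted fraction should lie between 19.7% and 39.4%. That flask gives 30.2%.

Readings and results were generated by integration for substances that don't exist; the scatter is artificial.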